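**Retrosynthetic overview**
- Waltherione K (10) ⇐ N-oxide 9 by an O→O methyl shift (4-methoxypyridine N-oxide → 1-methoxy-4-pyridone); 9 ⇐ tetrahydroquinoline 8 by N-oxidation.
- Key step: 8 ⇐ flat, achiral quinoline 7 by one carbocycle-selective asymmetric arene hydrogenation that creates C5 and C8 together, cis.
- 7 ⇐ 4-quinolone 6 (O-methylation) ⇐ Conrad–Limpach annulation of 2-methoxy-5-octylaniline (3) with methyl 2-methoxyacetoacetate (4).
- 3 ⇐ 5-bromo-2-methoxyaniline (1) + 1-octene (2) by B-alkyl Suzuki coupling.
- Ring order: benzene ring bought; pyridone ring built on it (step 3); the saturated carbocycle is unveiled by dearomatisation (step 5), not built.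

Assumption: methyl 2-methoxy-3-oxobutanoate (4) is treated as a catalogue compound; if it is not in stock it needs one extra step (Rh2(OAc)4-catalysed O–H insertion of methyl 2-diazoacetoacetate into MeOH).

Stereochemistry planned for: the target is (5S,8R), with the 5-octyl and 8-OMe groups cis.

**Step 1**
Reactants: 1 (5-bromo-2-methoxyaniline), 2 (1-octene)
Product: 3 (2-methoxy-5-octylaniline)
Conditions: 2, 9-BBN, THF, 0 °C→rt; then 1, Pd(dppf)Cl2 (3 mol %), aq K3PO4, THF/DMF, 65 °C
Reagents that add atoms: none besides the reactants (9-BBN, catalyst and base leave no atoms)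
Why: anti-Markovnikov hydroboration gives B-octyl-9-BBN, which undergoes B-alkyl Suzuki–Miyaura coupling with the aryl bromide; free ArNH2 and ArOMe are tolerated.

**Step 2**
Reactants: 3 (2-methoxy-5-octylaniline), 4 (methyl 2-methoxy-3-oxobutanoate)
Product: 5 (methyl (E)-2-methoxy-3-[(2-methoxy-5-octylphenyl)amino]but-2-enoate, N–H···O=C chelated enaminoester)
Conditions: p-TsOH (1 mol %), toluene, Dean–Stark, reflux
Reagents that add atoms: none (4 is a reactant; H2O is lost)
Why: first stage of the Conrad–Limpach synthesis; under mild acid catalysis the aniline condenses at the ketone to give the β-anilinoacrylate, not the anilide of the Knorr pathway.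

**Step 3**
Reactants: 5 (enaminoester)
Product: 6 (3,8-dimethoxy-2-methyl-5-octylquinolin-4(1H)-one)
Conditions: Ph2O, 250 °C, 20 min (5 added to the hot solvent)
Reagents that add atoms: none (MeOH is lost)
Why: Conrad–Limpach thermal cyclisation acylates the only free position ortho to nitrogen, which places the octyl group at C5 and the methoxy group at C8 of the 4-quinolone.

**Step 4**
Reactants: 6 (4-quinolone)
Product: 7 (3,4,8-trimethoxy-2-methyl-5-octylquinoline)
Conditions: MeI, Ag2CO3, toluene, 60 °C, dark
Reagents that add atoms: iodomethane, CI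
Why: silver-mediated O-alkylation of the ambident 4-quinolone; the nitrogen is flanked by the 2-methyl and the peri 8-OMe, so methylation goes to oxygen and gives the 4-methoxyquinoline.

**Step 5 (key step)**
Reactants: 7 (3,4,8-trimethoxy-2-methyl-5-octylquinoline)
Product: 8 ((5S,8R)-3,4,8-trimethoxy-2-methyl-5-octyl-5,6,7,8-tetrahydroquinoline; octyl and 8-OMe cis)
Conditions: [Ru(η3-methallyl)2(cod)] (5 mol %), PhTRAP (single antipode, 5.5 mol %), H2 (60 bar), i-PrOH, 80 °C, 48 h (Ru–bis-NHC/SINpEt as in-class alternative)
Reagents that add atoms: none (H2, [H][H], adds hydrogen only)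
Why: Proposed new method: carbocycle-selective asymmetric arene hydrogenation, extending the known Ru/trans-chelating-bisphosphine and Ru–NHC hydrogenations of 8-substituted quinolines, quinoxalines and alkoxynaphthalenes to a 5,8-disubstituted quinoline; the pyridine ring is fully substituted and its nitrogen is shielded by 2-Me and 8-OMe, so Ru should bind the benzo ring, and delivery of all three H2 from the metal-bound face without arene dissociation fixes the 5,8-cis relationship, while the chiral ligand selects the arene face and so the (5S,8R) configuration (the ligand antipode is chosen by a first screen of both, and ee is upgraded if needed by crystallising a dibenzoyl-tartrate salt of 8).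

**Step 6**
Reactants: 8 (tetrahydroquinoline)
Product: 9 ((5S,8R)-3,4,8-trimethoxy-2-methyl-5-octyl-5,6,7,8-tetrahydroquinoline 1-oxide)
Conditions: mCPBA (1.2 equiv), CH2Cl2, 0 °C→rt
Reagents that add atoms: mCPBA, O=C(OO)c1cccc(Cl)c1
Why: electrophilic N-oxidation of the electron-rich pyridine; there is no alkene or amine to compete, and C5 and C8 are untouched.

**Step 7**
Reactants: 9 (N-oxide)
Product: 10 (Waltherione K, (5S,8R)-1,3,8-trimethoxy-2-methyl-5-octyl-5,6,7,8-tetrahydroquinolin-4(1H)-one)
Conditions: MeI (5 equiv), MeCN, 85 °C, sealed tube, dark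
Reagents that add atoms: iodomethane, CI (supplies the N–O–CH3 carbon; the original C4–O–CH3 leaves as MeI, so the step is a net isomerisation)
Why: MeI O-methylates the N-oxide to a 1,4-dimethoxypyridinium iodide, and iodide then removes the now-activated C4 O-methyl by SN2 (the N-oxide counterpart of the MeI-promoted 4-methoxypyridine → N-methyl-4-pyridone isomerisation and of the thermal alkoxypyridine N-oxide → N-alkoxypyridone rearrangement); the 3- and 8-OMe groups are not activated, and the base-free conditions should leave C8 unepimerised.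

**Compound list**
1 | 5-bromo-2-methoxyaniline | COc1ccc(Br)cc1N | starting material
2 | 1-octene | C=CCCCCCC | starting material
3 | 2-methoxy-5-octylaniline | CCCCCCCCc1ccc(OC)c(N)c1 | intermediate
4 | methyl 2-methoxy-3-oxobutanoate | COC(=O)C(OC)C(C)=O | starting material
5 | methyl (E)-2-methoxy-3-[(2-methoxy-5-octylphenyl)amino]but-2-enoate | CCCCCCCCc1ccc(OC)c(N/C(C)=C(/OC)C(=O)OC)c1 | intermediate
6 | 3,8-dimethoxy-2-methyl-5-octylquinolin-4(1H)-one | CCCCCCCCc1ccc(OC)c2[nH]c(C)c(OC)c(=O)c12 | intermediate
7 | 3,4,8-trimethoxy-2-methyl-5-octylquinoline | CCCCCCCCc1ccc(OC)c2nc(C)c(OC)c(OC)c12 | intermediate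
8 | (5S,8R)-3,4,8-trimethoxy-2-methyl-5-octyl-5,6,7,8-tetrahydroquinoline | CCCCCCCC[C@H]1CC[C@@H](OC)c2c1c(OC)c(OC)c(C)n2 | intermediate
9 | (5S,8R)-3,4,8-trimethoxy-2-methyl-5-octyl-5,6,7,8-tetrahydroquinoline 1-oxide | CCCCCCCC[C@H]1CC[C@@H](OC)c2c1c(OC)c(OC)c(C)[n+]2[O-] | intermediate
10 | Waltherione K, (5S,8R)-1,3,8-trimethoxy-2-methyl-5-octyl-5,6,7,8-tetrahydroquinolin-4(1H)-one | CCCCCCCC[C@H]1CC[C@@H](OC)c2c1c(=O)c(OC)c(C)n2OC | target

**Totals**
Total steps: 7. Longest linear sequence: 7 (fully linear from 1).

**Three steps most likely to fail, with fallbacks**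
1. Step 5 (asymmetric arene hydrogenation). Risks are low ee, 8-OMe hydrogenolysis, catalyst inhibition by the N/8-OMe pocket, or slow reduction of the hindered ring. Fallback: drop catalyst control and resolve instead. Hydrogenate the 8-OTBS analogue of 7 with an achiral all-cis arene catalyst (Rh–CAAC or Rh/Al2O3), remove the silyl group, and resolve the rac-cis-8-ol with CAL-B/vinyl acetate (the 8R alcohol is expected to be acylated, by Kazlauskas' rule). Then cleave the acetate and O-methylate (NaH/MeI) to rejoin at 8.
2. Step 7 (N-oxide → N-methoxypyridone methyl shuttle). Risks are an unfavourable equilibrium or side reactions of the N-methoxypyridinium salt. Fallback: make the N–OMe by alkylating an N-hydroxypyridone. Hydrogenate quinolone 6 directly as in step 5, then O-benzylate at C4 (BnBr/Ag2CO3), N-oxidise (mCPBA), remove the benzyl group (H2, Pd/C) to give the 1-hydroxy-4-pyridone, and O-methylate the N–OH (MeI/K2CO3).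
3. Step 3 (Conrad–Limpach closure next to the octyl group). Risks are a sluggish cyclisation or decomposition at 250 °C. Fallback: reverse the order. Run steps 2–4 on bromoaniline 1 to give 5-bromo-3,4,8-trimethoxy-2-methylquinoline, then introduce the octyl chain last by B-octyl-9-BBN Suzuki (or octylzinc Negishi) coupling to reach 7.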